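**Abbreviations and numbering.** TBS = tert-butyldimethylsilyl, TBDPS = tert-butyldiphenylsilyl. Elemane numbering is used throughout: ring C5–C6–C7–C8–C9–C10; C14 = methyl on C10; C1=C2 = vinyl on C10; C4(=C3H2)–C15 on C5; C11(=C13H2)–C12 on C7. All ring compounds have 5α-H, 7α-H and 10β-CH3.

## Analysis of the target

The target 31 is an elemanolide: its only carbocycle is the cyclohexane C5–C6–C7–C8–C9–C10, trans-fused across C6–C7 to an α-methylene-γ-butyrolactone (O–C6, C7–C11(=C13H2)–C12=O). C10 is quaternary (C14 methyl, C1=C2 vinyl), C5 carries the allylic alcohol unit C4(=C3H2)–C15H2OH, C8 carries the (3′R)-3′,4′-dihydroxy-2′-methylidenebutanoate, and C9 is the only ring CH2. The ring holds five stereocentres, C5 (R), C6 (R), C7 (R), C8 (S) and C10 (S). The substituents alternate (5β-C4, 6α-O, 7β-C11, 8α-O), so in one chair all four and the C10 vinyl are equatorial and only C14 is axial; the sixth centre, C3′ (R), sits in a separable acid. Two features invite the strategy. First, C2=C1–C10–C5–C4=C3 is a 1,5-diene whose central σ-bond is the ring bond C5–C10, the bond that the presumed biosynthesis forms by Cope rearrangement of a cyclodeca-1(10),4-diene. Second, the carbinol C6 is flanked by two 2-propenyl units (C3/C4/C15 on C5 and C13/C11/C12 on C7), one oxidised to CH2OH and the other to the lactone carbonyl. The sensitive groups are two exo-methylene Michael acceptors, a primary allylic alcohol, and a side chain whose 4′-OH can lactonise onto its own ester under base and expel the C8 alkoxide; the end game must therefore be neutral or acidic. The hard parts are the vicinal quaternary/tertiary pair C10/C5 and the differentiation of O6, O8 and O15 and of the two propenyl units.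

## Retrosynthetic reasoning

**O8–C1′ ester and protecting groups (31 ⇐ 29 ⇐ 21 + 27).** The base-labile side chain is cut off first and is attached last, as its acetonide acid 27, to the free 8α-OH of lactone 21. This keeps C3′ out of the main line and makes the route convergent. Acid 27 goes back through 26 and 25 to the chiral-pool lactone 22, which already holds C3′. The forward reactions must be a neutral acylation and an acidic global deprotection.

**Lactone C12–O6 (21 ⇐ 20 ⇐ 17 ⇐ 16).** C12 is taken back to the methyl group of a C7 isopropenyl unit. This uncovers in 16 a trans-2-isopropenylcyclohexanol, the signature of a carbonyl-ene product. Forward, the allylic oxidation must pick the C11=C13 propenyl over the C3=C4 unit; the allylic silyloxy group on C15 deactivates the latter.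

**Ring bond C6–C7 (16 ⇐ 15).** The ring is opened at C6–C7 and not elsewhere because this is the only ring bond whose cleavage gives a stable acyclic pair: an aldehyde (C6) and a trisubstituted olefin (C7=C11). Forward, an intramolecular type I ene reaction closes the six-membered ring and sets C6 and C7. The chair places the existing C5, C8 and C10 substituents equatorial and relays them into the all-equatorial array.

**Bond C5–C10, the key cut (15 ⇐ 14 ⇐ 13 ⇐ 11).** The 1,5-diene C2=C1–C10–C5–C4=C3 is disconnected by a [3,3] shift in which O–C6 takes the place of C3–C4 of the biosynthetic Cope substrate, i.e. an ester-enolate Claisen rearrangement of the acyclic allyl ester 11. This gives the hindered bond, the quaternary C10, the tertiary C5, the C1=C2 vinyl group and the C6 carbon at the right place. Ester 11 has one stereocentre (C8) and no ring. Forward, a chiral boron enolate must control enolate geometry and face.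

**Ester C6–O–C2 and bond C8–C9 (11 ⇐ 6 + 10; 6 ⇐ 5 ⇐ 4 ⇐ 2 + 3; 10 ⇐ 9 ⇐ 8 ⇐ 7).** Ester 11 is split into allylic alcohol 6 and the β,γ-unsaturated acid 10. Alcohol 6 comes from a catalytic asymmetric vinylogous aldol reaction of dienolate 2 with enal 3, which forms C8–C9, sets C8 and delivers the (E)-trisubstituted C1=C10 olefin in one step. Acid 10 comes from the itaconate half-ester 7.

## Alternatives that were turned down

**Alternative 1:** the textbook Diels–Alder route. Disconnection: ring bonds C5–C6 and C9–C10. Forward key step: [4+2] cycloaddition of the 1-methoxy-3-silyloxy diene A1 (C6–C9) with dienone A2 (C5=C10, acyl on C5), giving cyclohexanone A3 after hydrolysis of the enol ether. Turned down for four reasons: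
- A2 is a β,β-disubstituted enone, hence a hindered and weak dienophile, and it is itself a 2-substituted 1,3-diene (C2=C1–C10=C5) that can react as the diene or dimerise.
- The Lewis acid needed to activate it would destroy A1.
- The endo rule puts the C5 acyl group and the C6 oxygen cis, so C5 or C6 must be corrected.
- The cycloaddition fixes only the C5/C10 pair. C4 methylenation, C7 alkylation, C8 reduction against the axial C14 methyl, lactonisation and α-methylenation would still follow one by one, for more steps than the chosen route.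

**Alternative 2:** the literal biomimetic route. Disconnection: C5–C10 by Cope rearrangement of the ten-membered lactone A4 (C2–C3 bond intact, C1=C10 and C4=C5 olefins). Forward key step: thermal [3,3] shift through the chair-like crossed conformer. Turned down for three reasons:
- A4 is harder to make than the target. It has the same C6, C7 and C8 centres, two geometrically defined trisubstituted ring olefins and a ten-membered ring that needs a macrocyclisation of a long acyclic chain.
- The Cope rearrangement of such dienes is an equilibrium reached only near 200 °C, where the methylene lactone and the acrylate polymerise.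
- The step would win two stereocentres and cost more than it wins.

**Alternative 3:** functionalisation of a preformed six-membered ring. Disconnection: the C1–C10 bond, then C4–C5 and C7–C11 one at a time. Forward key step: conjugate addition of a vinyl cuprate to enone A5 (C6 carbonyl, C8 silyloxy) with enolate trapping at C5. Turned down for three reasons:
- Cuprates add anti to a 5-substituent, so the product A6 has the vinyl group trans to O8, which is the wrong C10 configuration.
- The inverse order (methyl cuprate on a 3-vinyl enone) opens the 1,6-addition pathway.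
- The C5 alkenyl unit next to the quaternary centre, the C7 side chain and the C6 carbinol (axial hydride attack blocked by the axial C14) would each be set singly, with no step that forms stereocentres as a group.

Key step: step 9

Assumption (sense of induction): the (S,S)-bisphosphoramide of step 2 and the (R,R)-bromoborane of step 9 are taken to give the configurations drawn; if either induces the opposite sense, its enantiomer is used and nothing else changes.
Assumption (enolate geometry, step 9): ester 11 is taken to enolise like a simple alkanoate, so that Et3N in toluene/hexane places the C5 substituent cis to the allyloxy oxygen.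

## Route

Step 1
Reactants: 1 methyl 3-methylbut-2-enoate
Product: 2 tert-butyl[(1-methoxy-3-methylbuta-1,3-dien-1-yl)oxy]dimethylsilane
Conditions: LDA, THF, −78 °C; TBSCl, DMPU, −78 °C → rt
Reagents that add atoms: tert-butyl(chloro)dimethylsilane, CC(C)(C)[Si](C)(C)Cl
Why: Kinetic γ-deprotonation of the senecioate (methyl cis to the ester) and O-silylation of the dienolate give the silyl dienol ether; standard silyl ketene acetal formation.

Step 2
Reactants: 2 tert-butyl[(1-methoxy-3-methylbuta-1,3-dien-1-yl)oxy]dimethylsilane; 3 3-methylbut-2-enal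
Product: 4 methyl (2E,5S)-5-hydroxy-3,7-dimethylocta-2,6-dienoate
Conditions: SiCl4 (1.1 equiv), (S,S)-binaphthyldiamine-derived bisphosphoramide (5 mol %), i-Pr2NEt (cat.), CH2Cl2, −78 °C; then pH 7 buffer
Reagents that add atoms: none
Why: Vinylogous Mukaiyama aldol reaction under Lewis-base activation of SiCl4: the γ-carbon of 2 adds 1,2 to the enal and the (E)-enoate is regenerated (C8–C9 bond, geraniol-type C1=C10 olefin); the chiral phosphoramide-bound silicon cation differentiates the aldehyde faces and sets C8 (S).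

Step 3
Reactants: 4 methyl (2E,5S)-5-hydroxy-3,7-dimethylocta-2,6-dienoate
Product: 5 methyl (2E,5S)-5-[(tert-butyldimethylsilyl)oxy]-3,7-dimethylocta-2,6-dienoate
Conditions: TBSCl, imidazole, DMF, rt
Reagents that add atoms: tert-butyl(chloro)dimethylsilane, CC(C)(C)[Si](C)(C)Cl
Why: Routine silylation of the secondary allylic alcohol; the TBS ether survives all steps up to step 15 and can then be removed in the presence of the primary TBDPS ether.

Step 4
Reactants: 5 methyl (2E,5S)-5-[(tert-butyldimethylsilyl)oxy]-3,7-dimethylocta-2,6-dienoate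
Product: 6 (2E,5S)-5-[(tert-butyldimethylsilyl)oxy]-3,7-dimethylocta-2,6-dien-1-ol
Conditions: DIBAL-H (2.5 equiv), CH2Cl2, −78 °C; Rochelle salt
Reagents that add atoms: none
Why: 1,2-Reduction of the enoate to the allylic alcohol with retention of the (E)-geometry.

Step 5
Reactants: 7 4-methoxy-2-methylidene-4-oxobutanoic acid (monomethyl itaconate)
Product: 8 methyl 3-(hydroxymethyl)but-3-enoate
Conditions: BH3·SMe2 (1.05 equiv), THF, −10 → 20 °C; MeOH
Reagents that add atoms: none
Why: Borane reduces the free carboxylic acid through its acyloxyborane much faster than the ester or the electron-poor acrylic olefin; 8 should be silylated at once, before it lactonises.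

Step 6
Reactants: 8 methyl 3-(hydroxymethyl)but-3-enoate
Product: 9 methyl 3-{[(tert-butyldiphenylsilyl)oxy]methyl}but-3-enoate
Conditions: TBDPSCl, imidazole, CH2Cl2, 0 °C → rt
Reagents that add atoms: tert-butyl(chloro)diphenylsilane, CC(C)(C)[Si](Cl)(c1ccccc1)c1ccccc1
Why: Silylation of the primary allylic alcohol; TBDPS on O15 is stable to the acid that later removes the TBS group from O8.

Step 7
Reactants: 9 methyl 3-{[(tert-butyldiphenylsilyl)oxy]methyl}but-3-enoate
Product: 10 3-{[(tert-butyldiphenylsilyl)oxy]methyl}but-3-enoic acid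
Conditions: LiOH·H2O, THF/H2O (3:1), 0 °C; then 1 M HCl to pH 3
Reagents that add atoms: lithium hydroxide, [Li+].[OH-]
Why: Saponification of the methyl ester; at 0 °C acyl substitution is faster than α-deprotonation, and the carboxylate then resists enolisation, so the olefin should stay out of conjugation.

Step 8
Reactants: 6 (2E,5S)-5-[(tert-butyldimethylsilyl)oxy]-3,7-dimethylocta-2,6-dien-1-ol; 10 3-{[(tert-butyldiphenylsilyl)oxy]methyl}but-3-enoic acid
Product: 11 (2E,5S)-5-[(tert-butyldimethylsilyl)oxy]-3,7-dimethylocta-2,6-dien-1-yl 3-{[(tert-butyldiphenylsilyl)oxy]methyl}but-3-enoate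
Conditions: PPh3, DIAD, THF, 0 °C → rt
Reagents that add atoms: none
Why: Mitsunobu esterification activates the primary allylic alcohol and not the acid, so no activated β,γ-unsaturated acyl species forms that could isomerise to the conjugated ester; SN2 at the primary carbon keeps the (E)-olefin.

Step 9
Reactants: 11 (2E,5S)-5-[(tert-butyldimethylsilyl)oxy]-3,7-dimethylocta-2,6-dien-1-yl 3-{[(tert-butyldiphenylsilyl)oxy]methyl}but-3-enoate
Product: 13 (2R,3S)-3-{(2S)-2-[(tert-butyldimethylsilyl)oxy]-4-methylpent-3-en-1-yl}-2-(3-{[tert-butyl(diphenyl)silyl]oxy}prop-1-en-2-yl)-3-methylpent-4-enoic acid, via boron ketene acetal 12 (not isolated)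
Conditions: (R,R)-2-bromo-4,5-diphenyl-1,3-bis{[3,5-bis(trifluoromethyl)phenyl]sulfonyl}-1,3,2-diazaborolidine (1.3 equiv), Et3N (1.6 equiv), toluene/hexane, −78 °C; then 4 °C, 3–5 d; aqueous work-up (ligand recovered)
Reagents that add atoms: none
Why: Soft enolisation of the only acidic position (the allylic α-CH2 of the β,γ-unsaturated ester) by the chiral bromoborane and Et3N gives boron ketene acetal 12 with the C5 alkenyl group cis to the allyloxy oxygen, and 12 undergoes a concerted suprafacial [3,3] shift (Ireland–Claisen rearrangement) that breaks C2–O and forms C5–C10. The closest known reaction type is the enantioselective boron-mediated ester-enolate Claisen rearrangement of (E)-3,3-disubstituted allyl esters, used for the vicinal quaternary/tertiary pair of elemane-type skeletons. No ring is closed; the bond forms through a six-membered chair transition state. C10 is controlled by the (E)-geometry of the allyl part (C9 chain equatorial, C14 axial) and C5 by the enolate geometry (alkenyl group axial, H equatorial), which together give the 5R*,10S* relationship; the absolute sense comes from the C2-symmetric bis-sulfonamide ligand on boron, which shields one face of the ketene acetal. C8 is too remote to interfere, so the step is reagent-controlled and also turns the minor enantiomer left from step 2 into a separable diastereomer. The selectivities needed are enolate geometry (Et3N in a non-polar medium), chair over boat (acyclic (E)-trisubstituted olefin) and chemoselective enolisation (one enolisable ester; the silyl ethers should be inert at low temperature). In one operation the step makes the hindered C5–C10 bond, both of its stereocentres and the C1=C2 vinyl group, and leaves the C3=C4 unit and the C6 carbon where the ring closure needs them.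

Step 10
Reactants: 13 (2R,3S)-3-{(2S)-2-[(tert-butyldimethylsilyl)oxy]-4-methylpent-3-en-1-yl}-2-(3-{[tert-butyl(diphenyl)silyl]oxy}prop-1-en-2-yl)-3-methylpent-4-enoic acid
Product: 14 (2R,3S)-3-{(2S)-2-[(tert-butyldimethylsilyl)oxy]-4-methylpent-3-en-1-yl}-2-(3-{[tert-butyl(diphenyl)silyl]oxy}prop-1-en-2-yl)-3-methylpent-4-en-1-ol
Conditions: LiAlH4, THF, 0 °C → rt
Reagents that add atoms: none
Why: Hydride reduction of the hindered acid to the primary alcohol; silyl ethers and isolated olefins are untouched, and C5 is not epimerisable at the carboxylate stage.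

Step 11
Reactants: 14 (2R,3S)-3-{(2S)-2-[(tert-butyldimethylsilyl)oxy]-4-methylpent-3-en-1-yl}-2-(3-{[tert-butyl(diphenyl)silyl]oxy}prop-1-en-2-yl)-3-methylpent-4-en-1-ol
Product: 15 (2R,3S)-3-{(2S)-2-[(tert-butyldimethylsilyl)oxy]-4-methylpent-3-en-1-yl}-2-(3-{[tert-butyl(diphenyl)silyl]oxy}prop-1-en-2-yl)-3-methylpent-4-enal
Conditions: Dess–Martin periodinane, pyridine, CH2Cl2, 0 °C → rt; used crude
Reagents that add atoms: none
Why: Buffered, non-basic oxidation to the C6 aldehyde; the β,γ-unsaturated α-branched aldehyde is not purified on silica, so that C5 neither epimerises nor moves into conjugation.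

Step 12
Reactants: 15 (2R,3S)-3-{(2S)-2-[(tert-butyldimethylsilyl)oxy]-4-methylpent-3-en-1-yl}-2-(3-{[tert-butyl(diphenyl)silyl]oxy}prop-1-en-2-yl)-3-methylpent-4-enal
Product: 16 8α-[(tert-butyldimethylsilyl)oxy]-15-[(tert-butyldiphenylsilyl)oxy]elema-1,3,11(13)-trien-6α-ol
Conditions: Me2AlCl (1.2 equiv), CH2Cl2, −78 °C; Rochelle salt
Reagents that add atoms: none
Why: Lewis-acid-promoted type I intramolecular carbonyl-ene reaction (isopulegol-type) of the C6 aldehyde with the trisubstituted C7=C11 olefin closes C6–C7. In the chair the C4 unit, the C8 silyloxy group and the vinyl group are equatorial and only C14 is axial, so the new 6α-OH and the 7β-isopropenyl group should come out trans-diequatorial; the hydrogen comes from the (E)-methyl group.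

Step 13
Reactants: 16 8α-[(tert-butyldimethylsilyl)oxy]-15-[(tert-butyldiphenylsilyl)oxy]elema-1,3,11(13)-trien-6α-ol
Product: 17 8α-[(tert-butyldimethylsilyl)oxy]-15-[(tert-butyldiphenylsilyl)oxy]elema-1,3,11(13)-triene-6α,12-diol
Conditions: SeO2 (0.5 equiv), t-BuOOH (3 equiv), salicylic acid (cat.), CH2Cl2, 0 °C → rt
Reagents that add atoms: selenium dioxide (oxygen carrier), O=[Se]=O; tert-butyl hydroperoxide (stoichiometric oxygen source), CC(C)(C)OO
Why: Allylic oxidation by ene reaction and [2,3] shift at the methyl group of the C11=C13 propenyl unit (CH3 before CH); the C3=C4 olefin is deactivated by its allylic silyloxy group, as in the ω-selective oxidation of O-protected geraniol-type dienes, and the vinyl group has no allylic hydrogen.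

Step 14
Reactants: 17 8α-[(tert-butyldimethylsilyl)oxy]-15-[(tert-butyldiphenylsilyl)oxy]elema-1,3,11(13)-triene-6α,12-diol
Product: 20 8α-[(tert-butyldimethylsilyl)oxy]-15-[(tert-butyldiphenylsilyl)oxy]elema-1,3,11(13)-trien-12,6α-olide, via hydroxy enal 18 (not isolated), via lactol 19 (not isolated)
Conditions: TEMPO (0.2 equiv), PhI(OAc)2 (2.5 equiv), CH2Cl2, rt
Reagents that add atoms: none
Why: Oxoammonium oxidation takes the primary allylic alcohol to the enal, which closes with the 6α-OH to the lactol and is oxidised again to the trans-fused α-methylene lactone (oxidative lactonisation of a 1,4-diol); the secondary alcohol is not oxidised competitively.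

Step 15
Reactants: 20 8α-[(tert-butyldimethylsilyl)oxy]-15-[(tert-butyldiphenylsilyl)oxy]elema-1,3,11(13)-trien-12,6α-olide
Product: 21 15-[(tert-butyldiphenylsilyl)oxy]-8α-hydroxyelema-1,3,11(13)-trien-12,6α-olide
Conditions: 48% aq. HF/MeCN (1:19), 0 °C → rt
Reagents that add atoms: none
Why: Acidic fluoride cleaves the secondary TBS ether much faster than the primary TBDPS ether; the non-basic medium leaves the methylene lactone untouched.

Step 16
Reactants: 22 (4R)-4-hydroxyoxolan-2-one
Product: 25 (4R)-4-hydroxy-3-methylideneoxolan-2-one, via Mannich base 23 (not isolated), via methiodide 24 (not isolated)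
Conditions: LDA (2.2 equiv), THF, −78 → −40 °C; CH2=NMe2+ I−, −78 °C → rt; then MeI, MeOH, rt; then aq. NaHCO3, CH2Cl2
Reagents that add atoms: dimethyl(methylidene)ammonium iodide, C=[N+](C)C.[I-]
Why: Fráter–Seebach-type alkylation of the alkoxide–enolate dianion (a β-alkoxide cannot be expelled) with the iminium salt, then quaternisation and E1cB loss of trimethylamine (α-methylenation); the carbinol centre, the future C3′, is not touched.

Step 17
Reactants: 25 (4R)-4-hydroxy-3-methylideneoxolan-2-one
Product: 26 methyl 2-[(4R)-2,2-dimethyl-1,3-dioxolan-4-yl]prop-2-enoate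
Conditions: Me2C(OMe)2, MeOH, TsOH·H2O (cat.), rt
Reagents that add atoms: 2,2-dimethoxypropane, COC(C)(C)OC; methanol, CO
Why: Acid-catalysed methanolysis of the lactone is pulled to the open form by trapping the 3′,4′-diol as its acetonide, as with the parent hydroxy lactone; no bond to the stereocentre is broken.

Step 18
Reactants: 26 methyl 2-[(4R)-2,2-dimethyl-1,3-dioxolan-4-yl]prop-2-enoate
Product: 27 2-[(4R)-2,2-dimethyl-1,3-dioxolan-4-yl]prop-2-enoic acid
Conditions: LiOH·H2O, THF/H2O, 0 °C → rt; then 1 M HCl to pH 4, 0 °C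
Reagents that add atoms: lithium hydroxide, [Li+].[OH-]
Why: Saponification of the α-substituted acrylate (conjugate addition of hydroxide is slow); the brief, cold acidification keeps the acetonide.

Step 19
Reactants: 21 15-[(tert-butyldiphenylsilyl)oxy]-8α-hydroxyelema-1,3,11(13)-trien-12,6α-olide; 27 2-[(4R)-2,2-dimethyl-1,3-dioxolan-4-yl]prop-2-enoic acid
Product: 29 15-[(tert-butyldiphenylsilyl)oxy]-8α-({2-[(4R)-2,2-dimethyl-1,3-dioxolan-4-yl]prop-2-enoyl}oxy)elema-1,3,11(13)-trien-12,6α-olide, via mixed anhydride 28 (not isolated)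
Conditions: 27, 2,4,6-Cl3C6H2COCl, Et3N, toluene, rt; then 21, DMAP, toluene, rt
Reagents that add atoms: none
Why: Yamaguchi esterification: the hindered mixed anhydride passes the acryloyl group via its acylpyridinium to the equatorial 8α-OH; no stereocentre is formed and the lactone oxygen is already acylated, so no translactonisation is possible.

Step 20
Reactants: 29 15-[(tert-butyldiphenylsilyl)oxy]-8α-({2-[(4R)-2,2-dimethyl-1,3-dioxolan-4-yl]prop-2-enoyl}oxy)elema-1,3,11(13)-trien-12,6α-olide
Product: 31 8α-{[(3R)-3,4-dihydroxy-2-methylidenebutanoyl]oxy}-15-hydroxyelema-1,3,11(13)-trien-12,6α-olide (CNP0234188.1), via 15-alcohol acetonide 30 (not isolated)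
Conditions: HF·pyridine, THF, 0 °C → rt; then AcOH/H2O (4:1), 40 °C, same flask
Reagents that add atoms: none
Why: Fluoride removes the primary TBDPS ether and aqueous acetic acid hydrolyses the terminal acetonide; both stages are acidic, which avoids Michael addition to the two methylene acceptors and base-induced self-lactonisation of the side chain.

## Compound list

1 | methyl 3-methylbut-2-enoate | COC(=O)C=C(C)C | starting material
2 | tert-butyl[(1-methoxy-3-methylbuta-1,3-dien-1-yl)oxy]dimethylsilane (E/Z mixture at the ketene acetal) | COC(=CC(C)=C)O[Si](C)(C)C(C)(C)C | intermediate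
3 | 3-methylbut-2-enal | CC(C)=CC=O | starting material
4 | methyl (2E,5S)-5-hydroxy-3,7-dimethylocta-2,6-dienoate | COC(=O)/C=C(\C)C[C@H](O)C=C(C)C | intermediate
5 | methyl (2E,5S)-5-[(tert-butyldimethylsilyl)oxy]-3,7-dimethylocta-2,6-dienoate | COC(=O)/C=C(\C)C[C@H](O[Si](C)(C)C(C)(C)C)C=C(C)C | intermediate
6 | (2E,5S)-5-[(tert-butyldimethylsilyl)oxy]-3,7-dimethylocta-2,6-dien-1-ol | OC/C=C(\C)C[C@H](O[Si](C)(C)C(C)(C)C)C=C(C)C | intermediate
7 | 4-methoxy-2-methylidene-4-oxobutanoic acid (monomethyl itaconate) | COC(=O)CC(=C)C(=O)O | starting material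
8 | methyl 3-(hydroxymethyl)but-3-enoate | COC(=O)CC(=C)CO | intermediate
9 | methyl 3-{[(tert-butyldiphenylsilyl)oxy]methyl}but-3-enoate | COC(=O)CC(=C)CO[Si](c1ccccc1)(c1ccccc1)C(C)(C)C | intermediate
10 | 3-{[(tert-butyldiphenylsilyl)oxy]methyl}but-3-enoic acid | OC(=O)CC(=C)CO[Si](c1ccccc1)(c1ccccc1)C(C)(C)C | intermediate
11 | (2E,5S)-5-[(tert-butyldimethylsilyl)oxy]-3,7-dimethylocta-2,6-dien-1-yl 3-{[(tert-butyldiphenylsilyl)oxy]methyl}but-3-enoate | C=C(CO[Si](c1ccccc1)(c1ccccc1)C(C)(C)C)CC(=O)OC/C=C(\C)C[C@H](O[Si](C)(C)C(C)(C)C)C=C(C)C | intermediate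
12 | boron ketene acetal of 11: O-[(4R,5R)-4,5-diphenyl-1,3-bis{[3,5-bis(trifluoromethyl)phenyl]sulfonyl}-1,3,2-diazaborolidin-2-yl] ketene acetal, C5 alkenyl group cis to the allyloxy oxygen | C=C(CO[Si](c1ccccc1)(c1ccccc1)C(C)(C)C)/C=C(/OB1N(S(=O)(=O)c2cc(C(F)(F)F)cc(C(F)(F)F)c2)[C@H](c2ccccc2)[C@@H](c2ccccc2)N1S(=O)(=O)c1cc(C(F)(F)F)cc(C(F)(F)F)c1)OC/C=C(\C)C[C@H](O[Si](C)(C)C(C)(C)C)C=C(C)C | intermediate (not isolated)
13 | (2R,3S)-3-{(2S)-2-[(tert-butyldimethylsilyl)oxy]-4-methylpent-3-en-1-yl}-2-(3-{[tert-butyl(diphenyl)silyl]oxy}prop-1-en-2-yl)-3-methylpent-4-enoic acid | C=C[C@](C)(C[C@H](O[Si](C)(C)C(C)(C)C)C=C(C)C)[C@@H](C(=O)O)C(=C)CO[Si](c1ccccc1)(c1ccccc1)C(C)(C)C | intermediate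
14 | (2R,3S)-3-{(2S)-2-[(tert-butyldimethylsilyl)oxy]-4-methylpent-3-en-1-yl}-2-(3-{[tert-butyl(diphenyl)silyl]oxy}prop-1-en-2-yl)-3-methylpent-4-en-1-ol | C=C[C@](C)(C[C@H](O[Si](C)(C)C(C)(C)C)C=C(C)C)[C@@H](CO)C(=C)CO[Si](c1ccccc1)(c1ccccc1)C(C)(C)C | intermediate
15 | (2R,3S)-3-{(2S)-2-[(tert-butyldimethylsilyl)oxy]-4-methylpent-3-en-1-yl}-2-(3-{[tert-butyl(diphenyl)silyl]oxy}prop-1-en-2-yl)-3-methylpent-4-enal | C=C[C@](C)(C[C@H](O[Si](C)(C)C(C)(C)C)C=C(C)C)[C@@H](C=O)C(=C)CO[Si](c1ccccc1)(c1ccccc1)C(C)(C)C | intermediate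
16 | 8α-[(tert-butyldimethylsilyl)oxy]-15-[(tert-butyldiphenylsilyl)oxy]elema-1,3,11(13)-trien-6α-ol | C=C[C@]1(C)C[C@H](O[Si](C)(C)C(C)(C)C)[C@@H](C(C)=C)[C@H](O)[C@H]1C(=C)CO[Si](c2ccccc2)(c2ccccc2)C(C)(C)C | intermediate
17 | 8α-[(tert-butyldimethylsilyl)oxy]-15-[(tert-butyldiphenylsilyl)oxy]elema-1,3,11(13)-triene-6α,12-diol | C=C[C@]1(C)C[C@H](O[Si](C)(C)C(C)(C)C)[C@@H](C(=C)CO)[C@H](O)[C@H]1C(=C)CO[Si](c2ccccc2)(c2ccccc2)C(C)(C)C | intermediate
18 | 8α-[(tert-butyldimethylsilyl)oxy]-15-[(tert-butyldiphenylsilyl)oxy]-6α-hydroxyelema-1,3,11(13)-trien-12-al | C=C[C@]1(C)C[C@H](O[Si](C)(C)C(C)(C)C)[C@@H](C(=C)C=O)[C@H](O)[C@H]1C(=C)CO[Si](c2ccccc2)(c2ccccc2)C(C)(C)C | intermediate (not isolated)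
19 | 12,6α-lactol of 18 (C12 epimers) | C=C[C@]1(C)C[C@H](O[Si](C)(C)C(C)(C)C)[C@H]2C(=C)C(O)O[C@@H]2[C@H]1C(=C)CO[Si](c3ccccc3)(c3ccccc3)C(C)(C)C | intermediate (not isolated)
20 | 8α-[(tert-butyldimethylsilyl)oxy]-15-[(tert-butyldiphenylsilyl)oxy]elema-1,3,11(13)-trien-12,6α-olide | C=C[C@]1(C)C[C@H](O[Si](C)(C)C(C)(C)C)[C@H]2C(=C)C(=O)O[C@@H]2[C@H]1C(=C)CO[Si](c3ccccc3)(c3ccccc3)C(C)(C)C | intermediate
21 | 15-[(tert-butyldiphenylsilyl)oxy]-8α-hydroxyelema-1,3,11(13)-trien-12,6α-olide | C=C[C@]1(C)C[C@H](O)[C@H]2C(=C)C(=O)O[C@@H]2[C@H]1C(=C)CO[Si](c3ccccc3)(c3ccccc3)C(C)(C)C | intermediate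
22 | (4R)-4-hydroxyoxolan-2-one [(R)-3-hydroxy-γ-butyrolactone] | O=C1C[C@@H](O)CO1 | starting material
23 | (4R)-3-[(dimethylamino)methyl]-4-hydroxyoxolan-2-one (mainly 3,4-trans) | O=C1OC[C@H](O)C1CN(C)C | intermediate (not isolated)
24 | {[(4R)-4-hydroxy-2-oxooxolan-3-yl]methyl}trimethylammonium iodide | O=C1OC[C@H](O)C1C[N+](C)(C)C.[I-] | intermediate (not isolated)
25 | (4R)-4-hydroxy-3-methylideneoxolan-2-one | O=C1OC[C@H](O)C1=C | intermediate
26 | methyl 2-[(4R)-2,2-dimethyl-1,3-dioxolan-4-yl]prop-2-enoate | COC(=O)C(=C)[C@@H]1COC(C)(C)O1 | intermediate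
27 | 2-[(4R)-2,2-dimethyl-1,3-dioxolan-4-yl]prop-2-enoic acid | OC(=O)C(=C)[C@@H]1COC(C)(C)O1 | intermediate
28 | 2-[(4R)-2,2-dimethyl-1,3-dioxolan-4-yl]prop-2-enoic 2,4,6-trichlorobenzoic anhydride | C=C(C(=O)OC(=O)c1c(Cl)cc(Cl)cc1Cl)[C@@H]1COC(C)(C)O1 | intermediate (not isolated)
29 | 15-[(tert-butyldiphenylsilyl)oxy]-8α-({2-[(4R)-2,2-dimethyl-1,3-dioxolan-4-yl]prop-2-enoyl}oxy)elema-1,3,11(13)-trien-12,6α-olide | C=C[C@]1(C)C[C@H](OC(=O)C(=C)[C@@H]2COC(C)(C)O2)[C@H]2C(=C)C(=O)O[C@@H]2[C@H]1C(=C)CO[Si](c3ccccc3)(c3ccccc3)C(C)(C)C | intermediate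
30 | 8α-({2-[(4R)-2,2-dimethyl-1,3-dioxolan-4-yl]prop-2-enoyl}oxy)-15-hydroxyelema-1,3,11(13)-trien-12,6α-olide | C=C[C@]1(C)C[C@H](OC(=O)C(=C)[C@@H]2COC(C)(C)O2)[C@H]2C(=C)C(=O)O[C@@H]2[C@H]1C(=C)CO | intermediate (not isolated)
31 | 8α-{[(3R)-3,4-dihydroxy-2-methylidenebutanoyl]oxy}-15-hydroxyelema-1,3,11(13)-trien-12,6α-olide (CNP0234188.1) | C=C[C@]1(C)C[C@H](OC(=O)C(=C)[C@@H](O)CO)[C@H]2C(=C)C(=O)O[C@@H]2[C@H]1C(=C)CO | target

## Step count and least certain steps

Total step count: 20. Longest linear sequence: 14 steps (steps 1–4, 8–15, 19 and 20, from 1). Steps 5–7 (acid 10) and 16–18 (acid 27) are side branches.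

**Step 9 (key step).** The most likely failures are three: erosion of facial selectivity or the wrong enolate geometry with the alkenyl-substituted enolate; a rearrangement that is slow at the trisubstituted terminus; and loss of a silyl ether to the Lewis-acidic boron reagent during the long reaction time. Fallback: give up reagent control and use the C8 centre as an internal resolving handle. Setting out from 11, a classical Ireland–Claisen rearrangement (LDA, THF, −78 °C; TMSCl/Et3N; warm to rt; dilute HCl) proceeds through the trimethylsilyl ketene acetal of 11, F1. The chair transition state still fixes the C5/C10 relationship but not the face, so 13 should form together with the (2S,3R)-diastereomer of acid 13, F2. The two acids differ at two of three centres and are separated by chromatography; the route is rejoined at 13.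

**Step 12.** The allylic C8 silyl ether may ionise under the Lewis acid (elimination or allylic substitution), a stepwise cationic pathway may give chlorides or the cis isomer, and the β,γ-unsaturated aldehyde may isomerise before it cyclises. Fallback: a neutral organometallic ring closure. Setting out from 14, SeO2/t-BuOOH oxidises the (E)-methyl group of the trisubstituted olefin to the (E)-allylic alcohol–primary alcohol diol F3. CBr4/PPh3 at −40 °C converts the allylic hydroxyl, the more reactive of the two, to the allylic bromide F4. Dess–Martin oxidation gives the bromo aldehyde F5. CrCl2 in THF (Nozaki–Hiyama–Kishi allylation) then closes C6–C7 by γ-attack through a chair and regenerates the isopropenyl group; the route is rejoined at 16.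

**Step 13.** Oxidation may also occur at the C3=C4/C15 allyl ether unit, or run on to the enal with low conversion. Fallback: place the oxygen by epoxidation and eliminative opening instead of an ene oxidation. Setting out from 16, hydroxyl-directed epoxidation (VO(acac)2, t-BuOOH, CH2Cl2) should give the 11,13-epoxide of 16, F6. Diethylaluminium 2,2,6,6-tetramethylpiperidide (toluene, 0 °C) isomerises the 1,1-disubstituted epoxide to the 2-substituted allylic alcohol, which is 17; the route is rejoined at 17.

**Step 2.** Face selection may be insufficient with the β,β-disubstituted enal, or some α-attack of the dienolate may occur. Fallback: separate C–C bond formation from the creation of the stereocentre. Setting out from 2 and 3, a BF3·OEt2-mediated vinylogous Mukaiyama aldol reaction gives racemic methyl (2E)-5-hydroxy-3,7-dimethylocta-2,6-dienoate, F7. MnO2 oxidises it to methyl (2E)-3,7-dimethyl-5-oxoocta-2,6-dienoate, F8. Corey–Bakshi–Shibata reduction with the (R)-oxazaborolidine and catecholborane at −78 °C (alkenyl as the large group) returns the (S)-alcohol; the route is rejoined at 4.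

## Further compounds

F1 | step 9 | trimethylsilyl ketene acetal of 11 (alkenyl group cis to the allyloxy oxygen) | C=C(CO[Si](c1ccccc1)(c1ccccc1)C(C)(C)C)/C=C(/O[Si](C)(C)C)OC/C=C(\C)C[C@H](O[Si](C)(C)C(C)(C)C)C=C(C)C
F2 | step 9 | (2S,3R)-3-{(2S)-2-[(tert-butyldimethylsilyl)oxy]-4-methylpent-3-en-1-yl}-2-(3-{[tert-butyl(diphenyl)silyl]oxy}prop-1-en-2-yl)-3-methylpent-4-enoic acid | C=C[C@@](C)(C[C@H](O[Si](C)(C)C(C)(C)C)C=C(C)C)[C@H](C(=O)O)C(=C)CO[Si](c1ccccc1)(c1ccccc1)C(C)(C)C
F3 | step 12 | (2R,3S)-3-{(2S,3E)-2-[(tert-butyldimethylsilyl)oxy]-5-hydroxy-4-methylpent-3-en-1-yl}-2-(3-{[tert-butyl(diphenyl)silyl]oxy}prop-1-en-2-yl)-3-methylpent-4-en-1-ol | C=C[C@](C)(C[C@H](O[Si](C)(C)C(C)(C)C)/C=C(\C)CO)[C@@H](CO)C(=C)CO[Si](c1ccccc1)(c1ccccc1)C(C)(C)C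
F4 | step 12 | (2R,3S)-3-{(2S,3E)-5-bromo-2-[(tert-butyldimethylsilyl)oxy]-4-methylpent-3-en-1-yl}-2-(3-{[tert-butyl(diphenyl)silyl]oxy}prop-1-en-2-yl)-3-methylpent-4-en-1-ol | C=C[C@](C)(C[C@H](O[Si](C)(C)C(C)(C)C)/C=C(\C)CBr)[C@@H](CO)C(=C)CO[Si](c1ccccc1)(c1ccccc1)C(C)(C)C
F5 | step 12 | (2R,3S)-3-{(2S,3E)-5-bromo-2-[(tert-butyldimethylsilyl)oxy]-4-methylpent-3-en-1-yl}-2-(3-{[tert-butyl(diphenyl)silyl]oxy}prop-1-en-2-yl)-3-methylpent-4-enal | C=C[C@](C)(C[C@H](O[Si](C)(C)C(C)(C)C)/C=C(\C)CBr)[C@@H](C=O)C(=C)CO[Si](c1ccccc1)(c1ccccc1)C(C)(C)C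
F6 | step 13 | 11,13-epoxide of 16 (C11 epimers; either serves) | C=C[C@]1(C)C[C@H](O[Si](C)(C)C(C)(C)C)[C@@H](C2(C)CO2)[C@H](O)[C@H]1C(=C)CO[Si](c3ccccc3)(c3ccccc3)C(C)(C)C
F7 | step 2 | racemic methyl (2E)-5-hydroxy-3,7-dimethylocta-2,6-dienoate | COC(=O)/C=C(\C)CC(O)C=C(C)C
F8 | step 2 | methyl (2E)-3,7-dimethyl-5-oxoocta-2,6-dienoate | COC(=O)/C=C(\C)CC(=O)C=C(C)C
A1 | alternative 1 | (1E)-1-methoxy-3-[(trimethylsilyl)oxy]buta-1,3-diene | CO/C=C/C(=C)O[Si](C)(C)C
A2 | alternative 1 | (3E)-1-[(tert-butyldiphenylsilyl)oxy]-4-methylhexa-3,5-dien-2-one | C=C/C(C)=C/C(=O)CO[Si](c1ccccc1)(c1ccccc1)C(C)(C)C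
A3 | alternative 1 | endo cycloadduct, 4-{[(tert-butyldiphenylsilyl)oxy]acetyl}-3-methoxy-5-methyl-5-vinylcyclohexan-1-one (3-methoxy cis to the 4-acyl group, acyl trans to vinyl) | C=C[C@]1(C)CC(=O)C[C@@H](OC)[C@H]1C(=O)CO[Si](c2ccccc2)(c2ccccc2)C(C)(C)C
A4 | alternative 2 | 8α-[(tert-butyldimethylsilyl)oxy]-15-[(tert-butyldiphenylsilyl)oxy]germacra-1(10)E,4Z,11(13)-trien-12,6α-olide | C/C1=C\CC/C(CO[Si](c2ccccc2)(c2ccccc2)C(C)(C)C)=C/[C@H]2OC(=O)C(=C)[C@@H]2[C@@H](O[Si](C)(C)C(C)(C)C)C1
A5 | alternative 3 | (5S)-5-[(tert-butyldimethylsilyl)oxy]-3-methylcyclohex-2-en-1-one | CC1=CC(=O)C[C@@H](O[Si](C)(C)C(C)(C)C)C1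
A6 | alternative 3 | (5S)-5-[(tert-butyldimethylsilyl)oxy]-3-ethenyl-3-methylcyclohexan-1-one with the vinyl group trans to the silyloxy group | C=C[C@@]1(C)C[C@H](O[Si](C)(C)C(C)(C)C)CC(=O)C1
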